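**Retrosynthetic overview**
1. Target 25 ⇐ acetylation of the C19 alcohol 24, the cis-fused α-methylene lactone.
2. 24 ⇐ C–B oxidation and lactonisation of the 14-membered allylboronate 22 ⇐ ring-contracting 1,2-metalate shift of the 15-membered cyclic bis(alkenyl)borate 21, triggered by Pd and methyl 2-bromoacrylate (forms C2–C3 and C1–C15, sets C1 and C2).
3. 21 ⇐ Br/Li exchange on the linear Z-bromoalkene / E-alkenylboronate 19 ⇐ Z-selective cross-metathesis of terminal alkene 17.
4. 17 ⇐ Negishi sp3–sp2 coupling (C6–C7) of homoallylic iodide 5 (from but-3-yn-1-ol) with vinyl iodide 15.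
5. 15 ⇐ anti-carbomagnesiation/iodination of propargyl alcohol with the Grignard reagent of bromide 10 (from hex-1-en-5-yne and oxirane). Ring order: 15-membered boracycle → 14-membered carbocycle → γ-lactone.

Conventions: cembrane numbering is used for the chain and ring (C1 ring-fusion CH, C2 CH–O, C15 lactone α-carbon, C19 the CH2O carbon). "B(mac)" is the boronic ester of cis-1,2-dimethylacenaphthylene-1,2-diol (mac-diol), used as an auxiliary ligand on boron.
Assumption: (Sp,Sp)-MandyPhos is taken as the ligand antipode that sends Pd to the Re face of C1 in borate 21; if the opposite sense is found, the (Rp,Rp) antipode is used with nothing else changed.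

**Step 1**
Reactants: 1 but-3-yn-1-ol
Product: 4 (3E)-3-methyl-4-[B(mac)]but-3-en-1-ol, via alkenylalane 2 (not isolated), via boronic acid 3 (not isolated)
Conditions: Me3Al (3 equiv), Cp2ZrCl2 (20 mol %), CH2Cl2, 0→23 °C; B(OMe)3, −30→23 °C; 1 M HCl; then mac-diol, MgSO4, CH2Cl2, 23 °C
Reagents that add atoms: trimethylaluminium C[Al](C)C; trimethyl borate COB(OC)OC; mac-diol C[C@]1(O)[C@@](C)(O)c2cccc3cccc1c23
Why: Zr-catalysed syn-carboalumination (Negishi) puts Me on the internal and Al on the terminal alkyne carbon (C3=C4 E, Me cis to metal), and Al→B transmetalation followed by diol condensation keeps that geometry.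

**Step 2**
Reactants: 4 (3E)-3-methyl-4-[B(mac)]but-3-en-1-ol
Product: 5 B(mac) ester of [(1E)-4-iodo-2-methylbut-1-en-1-yl]boronic acid
Conditions: I2, PPh3, imidazole, CH2Cl2, 0 °C
Reagents that add atoms: iodine II
Why: Appel iodination of a primary alcohol is an SN2 displacement of the alkoxyphosphonium that leaves the alkenylboronate untouched.

**Step 3**
Reactants: 6 hex-1-en-5-yne; 7 oxirane
Product: 9 (3E)-4-methylocta-3,7-dien-1-ol, via alkenylalane 8 (not isolated)
Conditions: Me3Al (2 equiv), Cp2ZrCl2 (20 mol %), CH2Cl2, 23 °C; evaporate; n-BuLi (1 equiv), hexane/THF, −78 °C; oxirane, −78→23 °C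
Reagents that add atoms: trimethylaluminium C[Al](C)C
Why: Negishi carboalumination is selective for the alkyne over the terminal alkene and sets C11=C12 as E, and the derived lithium alkenylalanate opens oxirane with retention at the sp2 carbon.

**Step 4**
Reactants: 9 (3E)-4-methylocta-3,7-dien-1-ol
Product: 10 (5E)-8-bromo-5-methylocta-1,5-diene
Conditions: CBr4, PPh3, CH2Cl2, 0 °C
Reagents that add atoms: carbon tetrabromide BrC(Br)(Br)Br
Why: Appel bromination converts the primary homoallylic alcohol under neutral conditions without touching either alkene.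

**Step 5**
Reactants: 10 (5E)-8-bromo-5-methylocta-1,5-diene; 11 prop-2-yn-1-ol
Product: 14 (2Z)-3-iodo-2-[(3E)-4-methylocta-3,7-dien-1-yl]prop-2-en-1-ol, via Grignard reagent 12 (not isolated), via vinylmagnesium chelate 13 (not isolated)
Conditions: 10, Mg, THF, 40 °C; added to 11 pre-treated with i-PrMgCl (1.0 equiv) and CuI (10 mol %), Et2O/THF, −10→23 °C; then I2, −40→0 °C
Reagents that add atoms: iodine II
Why: Cu-catalysed anti-carbomagnesiation of the propargylic magnesium alkoxide (Duboudin-type) adds the alkyl group to the internal carbon and leaves a five-membered chelated vinylmagnesium, whose iodinolysis with retention gives the vinyl iodide with I cis to CH2OH (C7=C8 geometry set).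

**Step 6**
Reactants: 14 (2Z)-3-iodo-2-[(3E)-4-methylocta-3,7-dien-1-yl]prop-2-en-1-ol
Product: 15 triethylsilyl ether of 14
Conditions: TESCl, imidazole, CH2Cl2, 0 °C
Reagents that add atoms: chlorotriethylsilane CC[Si](Cl)(CC)CC
Why: Standard silylation masks the C19 alcohol against the Mo alkylidene and t-BuLi used later.

**Step 7**
Reactants: 5 B(mac) ester of [(1E)-4-iodo-2-methylbut-1-en-1-yl]boronic acid; 15 triethylsilyl ether of 14
Product: 17 B(mac) ester of [(1E,5Z,9E)-2,10-dimethyl-6-(triethylsilyloxymethyl)tetradeca-1,5,9,13-tetraen-1-yl]boronic acid, via alkylzinc iodide 16 (not isolated)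
Conditions: 5, Zn dust, LiCl, THF, 30 °C; then 15, Pd(OAc)2 (2 mol %), SPhos (4 mol %), THF, 23→40 °C
Reagents that add atoms: none
Why: Negishi sp3–sp2 coupling proceeds with retention at the vinyl iodide (C6 ends cis to CH2OTES), and the alkenyl-B(mac) is inert because no base is present to activate boron.

**Step 8**
Reactants: 17 (as above); 18 (Z)-1,2-dibromoethene (the commercial Z/E mixture can be used, only the Z isomer is productive)
Product: 19 B(mac) ester of [(1E,5Z,9E,13Z)-14-bromo-2,10-dimethyl-6-(triethylsilyloxymethyl)tetradeca-1,5,9,13-tetraen-1-yl]boronic acid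
Conditions: Mo monoaryloxide pyrrolide alkylidene (5 mol %), 18 (5 equiv), C6H6, 22 °C
Reagents that add atoms: none
Why: Kinetically Z-selective cross-metathesis of a terminal alkene with a 1,2-dihaloethene gives the Z-alkenyl bromide, and the trisubstituted alkenes and the alkenylboronate do not enter the catalytic cycle.

**Step 9**
Reactants: 19 (as above); 20 methyl 2-bromoprop-2-enoate
Product: 24 (1S,2S,3E,7Z,11E)-19-hydroxycembra-3,7,11,15(17)-tetraen-16,2-olide (cis-fused α-methylene-γ-lactone on the 14-membered ring), via cyclic lithium borate 21 (not isolated), via allylboronate 22 (not isolated), via hydroxy ester 23 (not isolated)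
Conditions: 19 added by syringe pump to t-BuLi (2.1 equiv), Et2O, −78 °C (final 2 mM); concentrate; Pd(OAc)2 (5 mol %), (Sp,Sp)-MandyPhos (6 mol %), NaOTf (3 equiv), 20 (1.3 equiv), THF, 40 °C; then NaBO3·4H2O, THF/H2O, 23 °C; then PPTS, MeOH, 23 °C
Reagents that add atoms: sodium perborate O=BO[O-].[Na+]
Why: Proposed new method: a ring-contracting, enantioselective Pd-catalysed conjunctive cross-coupling, in which Br/Li exchange unveils a Z-alkenyllithium that closes onto the remote alkenyl-B(mac) to give the 15-membered bis(alkenyl)borate 21; cationic L*Pd(II)[C(=CH2)CO2Me] (oxidative addition to 20, halide scavenged by NaOTf) binds the less substituted Z-C1=C2 bond anti to the B–C3 bond and induces a 1,2-metalate shift of the trisubstituted alkenyl carbon C3 from boron to C2, so the boracycle contracts to the 14-membered carbocycle with boron now exocyclic, and C(sp3)–C(sp2) reductive elimination then forms C1–C15; anti addition across the Z-alkene gives the C1/C2 relative configuration of the cis-lactone, the ligand sets the absolute sense (Pd on the Re face of C1, C3 delivered to the Re face of C2), and stereoretentive C–B oxidation, lactonisation and concomitant TES cleavage give 24; the closest known reactions are the intermolecular Pd/MandyPhos conjunctive coupling of bis(alkenyl)borates and of β-substituted alkenyl-B(mac) ate complexes, and the electrophile-induced ring contraction of small cyclic alkenylboronate complexes.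

**Step 10**
Reactants: 24 (as above)
Product: 25 (1S,2S,3E,7Z,11E)-19-acetoxycembra-3,7,11,15(17)-tetraen-16,2-olide (target)
Conditions: Ac2O, pyridine, DMAP (cat.), CH2Cl2, 0 °C
Reagents that add atoms: acetic anhydride CC(=O)OC(C)=O
Why: Acylation of the only free (primary allylic) hydroxyl under mild nucleophilic catalysis leaves the lactone and all stereo-elements untouched.

**Compound list**
1 | but-3-yn-1-ol | C#CCCO | starting material
2 | dimethyl[(1E)-4-(dimethylaluminooxy)-2-methylbut-1-en-1-yl]alane | C[Al](C)OCC/C(C)=C/[Al](C)C | intermediate (not isolated)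
3 | [(1E)-4-hydroxy-2-methylbut-1-en-1-yl]boronic acid | OCC/C(C)=C/B(O)O | intermediate (not isolated)
4 | (3E)-3-methyl-4-[B(mac)]but-3-en-1-ol | OCC/C(C)=C/B1O[C@@]2(C)c3cccc4cccc(c34)[C@@]2(C)O1 | intermediate
5 | B(mac) ester of [(1E)-4-iodo-2-methylbut-1-en-1-yl]boronic acid | ICC/C(C)=C/B1O[C@@]2(C)c3cccc4cccc(c34)[C@@]2(C)O1 | intermediate
6 | hex-1-en-5-yne | C#CCCC=C | starting material
7 | oxirane | C1CO1 | starting material
8 | dimethyl[(1E)-2-methylhexa-1,5-dien-1-yl]alane | C=CCC/C(C)=C/[Al](C)C | intermediate (not isolated)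
9 | (3E)-4-methylocta-3,7-dien-1-ol | C=CCC/C(C)=C/CCO | intermediate
10 | (5E)-8-bromo-5-methylocta-1,5-diene | C=CCC/C(C)=C/CCBr | intermediate
11 | prop-2-yn-1-ol | C#CCO | starting material
12 | [(3E)-4-methylocta-3,7-dien-1-yl]magnesium bromide | C=CCC/C(C)=C/CC[Mg]Br | intermediate (not isolated)
13 | 4-[(3E)-4-methylocta-3,7-dien-1-yl]-2,5-dihydro-1,2-oxamagnesole (chelated vinylmagnesium alkoxide) | C=CCC/C(C)=C/CCC1=C[Mg]OC1 | intermediate (not isolated)
14 | (2Z)-3-iodo-2-[(3E)-4-methylocta-3,7-dien-1-yl]prop-2-en-1-ol | OC/C(=C\I)CC/C=C(\C)CCC=C | intermediate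
15 | triethyl{[(2Z)-3-iodo-2-[(3E)-4-methylocta-3,7-dien-1-yl]prop-2-en-1-yl]oxy}silane | CC[Si](CC)(CC)OC/C(=C\I)CC/C=C(\C)CCC=C | intermediate
16 | {(3E)-3-methyl-4-[B(mac)]but-3-en-1-yl}zinc iodide | I[Zn]CC/C(C)=C/B1O[C@@]2(C)c3cccc4cccc(c34)[C@@]2(C)O1 | intermediate (not isolated)
17 | B(mac) ester of [(1E,5Z,9E)-2,10-dimethyl-6-(triethylsilyloxymethyl)tetradeca-1,5,9,13-tetraen-1-yl]boronic acid | C=CCC/C(C)=C/CC/C(CO[Si](CC)(CC)CC)=C/CC/C(C)=C/B1O[C@@]2(C)c3cccc4cccc(c34)[C@@]2(C)O1 | intermediate
18 | (Z)-1,2-dibromoethene | Br/C=C\Br | starting material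
19 | B(mac) ester of [(1E,5Z,9E,13Z)-14-bromo-2,10-dimethyl-6-(triethylsilyloxymethyl)tetradeca-1,5,9,13-tetraen-1-yl]boronic acid | Br/C=C\CC/C(C)=C/CC/C(CO[Si](CC)(CC)CC)=C/CC/C(C)=C/B1O[C@@]2(C)c3cccc4cccc(c34)[C@@]2(C)O1 | intermediate
20 | methyl 2-bromoprop-2-enoate | C=C(Br)C(=O)OC | starting material
21 | lithium cyclic borate, mac-boron bridging C2 and C3 in a 15-membered ring (B, Z-C2=C1, C14, C13, E-C12(Me)=C11, C10, C9, C8(CH2OTES)=C7, C6, C5, E-C4(Me)=C3); mixture of boron epimers | [Li+].CC[Si](CC)(CC)OC/C1=C\CC/C(C)=C/[B-]2(O[C@@]3(C)c4cccc5cccc(c45)[C@@]3(C)O2)/C=C\CC/C(C)=C/CC1 | intermediate (not isolated)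
22 | methyl 2-[(1R,2S,3E,7Z,11E)-2-B(mac)-4,12-dimethyl-8-(triethylsilyloxymethyl)cyclotetradeca-3,7,11-trien-1-yl]prop-2-enoate | COC(=O)C(=C)[C@H]1[C@@H](B2O[C@@]3(C)c4cccc5cccc(c45)[C@@]3(C)O2)/C=C(\C)CC/C=C(\CO[Si](CC)(CC)CC)CC/C=C(\C)CC1 | intermediate (not isolated)
23 | methyl 2-[(1S,2S,3E,7Z,11E)-2-hydroxy-4,12-dimethyl-8-(triethylsilyloxymethyl)cyclotetradeca-3,7,11-trien-1-yl]prop-2-enoate | COC(=O)C(=C)[C@H]1[C@@H](O)/C=C(\C)CC/C=C(\CO[Si](CC)(CC)CC)CC/C=C(\C)CC1 | intermediate (not isolated)
24 | (1S,2S,3E,7Z,11E)-19-hydroxycembra-3,7,11,15(17)-tetraen-16,2-olide | C=C1C(=O)O[C@H]2/C=C(\C)CC/C=C(\CO)CC/C=C(\C)CC[C@@H]12 | intermediate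
25 | (1S,2S,3E,7Z,11E)-19-acetoxycembra-3,7,11,15(17)-tetraen-16,2-olide | C=C1C(=O)O[C@H]2/C=C(\C)CC/C=C(\COC(C)=O)CC/C=C(\C)CC[C@@H]12 | target

**Step count**
Total: 10 steps. Longest linear sequence: 8 steps (steps 3, 4, 5, 6, 7, 8, 9, 10); steps 1 and 2 form the convergent branch.

**Steps most likely to fail and their fallbacks**

Step 9 (the proposed new ring-contracting conjunctive coupling). Risks are oligomeric rather than cyclic borate formation, direct Suzuki-type transfer of an alkenyl group to Pd, and insufficient enantiocontrol. The fallback uses known chemistry, sets out from 17 and comes back at 24. The alkenyl-B(mac) terminus of 17 is homologated with chloromethyllithium (BrCH2Cl, n-BuLi, −78 °C, Matteson) to the allylboronate F1 and oxidised in the same pot (NaBO3) to the (2E)-allylic alcohol F2. MnO2 gives the enal F3. Cross-metathesis of its terminal alkene with methyl 2-(bromomethyl)acrylate (Hoveyda–Grubbs II) gives the (Z)-2-(bromomethyl)enoate F4. A high-dilution Nozaki–Hiyama reaction (CrCl2, THF), the established intramolecular 2-(alkoxycarbonyl)allylation that closes cembranolide rings together with their cis-α-methylene lactone, gives the TES-protected lactone F5. A chiral carbazole–bis(oxazoline) Cr(II) catalyst of the kind used for intermolecular 2-(alkoxycarbonyl)allylations would be tried for enantiocontrol, otherwise the racemate is resolved by chiral HPLC. PPTS in MeOH then gives 24.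

Step 5 (Cu-catalysed carbomagnesiation with a valuable primary alkyl Grignard reagent; moderate yields and competing alkyne deprotonation are typical). The fallback sets out from 11 and comes back at 17, replacing carbometalation by two cross-couplings on a dihaloalkene template. Anti-addition of I2 to 11 gives (E)-2,3-diiodoprop-2-en-1-ol F6, which is silylated to the TES ether F7. Site-selective Negishi coupling of the less hindered terminal C–I bond with alkylzinc 16 gives the iodo diene F8. A second Negishi coupling of the internal C–I bond with the alkylzinc bromide F9 (from bromide 10, Zn, LiCl) gives 17. Both couplings go with retention, and the trans-diiodide geometry places C6 cis to CH2OTES.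

Step 8 (late-stage Z-selective cross-metathesis with an air-sensitive Mo catalyst). The fallback sets out from 17 and comes back at 21, using C–H silylation in place of metathesis. Ir-catalysed Z-selective dehydrogenative silylation of the terminal alkene ([Ir(OMe)(cod)]2, dtbpy, Et3SiH, norbornene, THF, 40 °C) gives the (Z)-vinylsilane F10. Iododesilylation with retention (NIS, 2,6-lutidine, HFIP, 0 °C) gives the (Z)-iodoalkene F11. I/Li exchange under the step 9 conditions then gives the same cyclic borate 21.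

**Further compounds**
F1 | step 9 | B(mac) ester of [(2E,6Z,10E)-3,11-dimethyl-7-(triethylsilyloxymethyl)pentadeca-2,6,10,14-tetraen-1-yl]boronic acid | C=CCC/C(C)=C/CC/C(CO[Si](CC)(CC)CC)=C/CC/C(C)=C/CB1O[C@@]2(C)c3cccc4cccc(c34)[C@@]2(C)O1
F2 | step 9 | (2E,6Z,10E)-3,11-dimethyl-7-(triethylsilyloxymethyl)pentadeca-2,6,10,14-tetraen-1-ol | C=CCC/C(C)=C/CC/C(CO[Si](CC)(CC)CC)=C/CC/C(C)=C/CO
F3 | step 9 | (2E,6Z,10E)-3,11-dimethyl-7-(triethylsilyloxymethyl)pentadeca-2,6,10,14-tetraenal | C=CCC/C(C)=C/CC/C(CO[Si](CC)(CC)CC)=C/CC/C(C)=C/C=O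
F4 | step 9 | methyl (2Z,6E,10Z,14E)-2-(bromomethyl)-7,15-dimethyl-16-oxo-11-(triethylsilyloxymethyl)hexadeca-2,6,10,14-tetraenoate | COC(=O)/C(CBr)=C/CC/C(C)=C/CC/C(CO[Si](CC)(CC)CC)=C/CC/C(C)=C/C=O
F5 | step 9 | triethylsilyl ether of 24 | C=C1C(=O)O[C@H]2/C=C(\C)CC/C=C(\CO[Si](CC)(CC)CC)CC/C=C(\C)CC[C@@H]12
F6 | step 5 | (E)-2,3-diiodoprop-2-en-1-ol | OC/C(I)=C\I
F7 | step 5 | triethylsilyl ether of F6 | CC[Si](CC)(CC)OC/C(I)=C\I
F8 | step 5 | B(mac) ester of [(1E,5E)-6-iodo-2-methyl-7-(triethylsilyloxy)hepta-1,5-dien-1-yl]boronic acid | CC[Si](CC)(CC)OC/C(I)=C\CC/C(C)=C/B1O[C@@]2(C)c3cccc4cccc(c34)[C@@]2(C)O1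
F9 | step 5 | [(3E)-4-methylocta-3,7-dien-1-yl]zinc bromide | C=CCC/C(C)=C/CC[Zn]Br
F10 | step 8 | B(mac) ester of [(1E,5Z,9E,13Z)-2,10-dimethyl-14-(triethylsilyl)-6-(triethylsilyloxymethyl)tetradeca-1,5,9,13-tetraen-1-yl]boronic acid | CC[Si](CC)(CC)/C=C\CC/C(C)=C/CC/C(CO[Si](CC)(CC)CC)=C/CC/C(C)=C/B1O[C@@]2(C)c3cccc4cccc(c34)[C@@]2(C)O1
F11 | step 8 | B(mac) ester of [(1E,5Z,9E,13Z)-14-iodo-2,10-dimethyl-6-(triethylsilyloxymethyl)tetradeca-1,5,9,13-tetraen-1-yl]boronic acid | I/C=C\CC/C(C)=C/CC/C(CO[Si](CC)(CC)CC)=C/CC/C(C)=C/B1O[C@@]2(C)c3cccc4cccc(c34)[C@@]2(C)O1
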